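The retrosynthesis first cuts the depside ester bond between the ring A C1' carbonyl and the C4 oxygen of ring B. The resulting acid and phenol differ only at C3 (CHO against CH3) and in the ester, so both trace back to methyl 3-formyl-2,4-dihydroxy-5,6-dimethylbenzoate.
From that benzoate the C3'–CHO bond and two O-methyl protecting groups are taken away, and the benzene ring is then cut at C5'–C6' and C3'–C4'.
Enabling feature: in ring A the C1' carboxyl is para to the C4' oxygen, C5' next to that oxygen bears CH3, and C2'–O and C6'–CH3 flank the carboxyl. C1', C2', C3' and C6' are therefore C5, C4, C3 and C6 of a 4-alkoxy-6-methyl-2-pyranone-5-carboxylate, and C4'/C5' are the alkene carbons of the dimethyl ketene acetal of propanoate.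
Forward: the pyranone is made in three steps and the ketene acetal in one. Cycloaddition with loss of CO2 and methanol closes the only carbocycle that has to be built. Formylation and ether cleavage follow, one portion is reduced (ring B), one is hydrolysed (ring A), and a carbodiimide joins the halves.
The target has no stereocentre, and the transient ones of the cycloadduct vanish on aromatization.

Key step: step 5

Remark: 3 and 4 are each drawn as one tautomer. Compounds 8 and 9 arise as racemates (8 as an endo/exo mixture), so no configuration is written for them. Compounds 20 and 21 are bought only if the fallback to step 5 is used.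

Step 1
Reactants: 1 dimethyl 3-oxopentanedioate; 2 acetyl chloride
Product: 3 dimethyl 2-acetyl-3-oxopentanedioate
Conditions: MgCl2, pyridine, CH2Cl2, 0 °C to rt; then 1 M HCl
Reagents that add atoms: none
Why: Soft enolization with MgCl2/pyridine followed by C-acylation of a β-keto ester, in which chelation to magnesium favours carbon over oxygen attack and the more acidic product stays chelated, which should prevent a second acylation.

Step 2
Reactants: 3 dimethyl 2-acetyl-3-oxopentanedioate
Product: 4 methyl 4-hydroxy-6-methyl-2-oxo-2H-pyran-5-carboxylate
Conditions: conc. H2SO4, 0 °C to rt; then ice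
Reagents that add atoms: none
Why: Acid-catalysed enol lactonization (6-exo-trig) of a 3,5-dioxo ester, the standard closure to 4-hydroxy-2-pyranones: the enol oxygen of the acetyl group attacks the remote ester, methanol leaves, and the C2 ester stays as the 5-carboxylate.

Step 3
Reactants: 4 methyl 4-hydroxy-6-methyl-2-oxo-2H-pyran-5-carboxylate
Product: 5 methyl 4-methoxy-6-methyl-2-oxo-2H-pyran-5-carboxylate
Conditions: Me2SO4, K2CO3, acetone, reflux
Reagents that add atoms: dimethyl sulfate, COS(=O)(=O)OC
Why: O-alkylation of a vinylogous acid with a hard methylating agent, under conditions that convert 4-hydroxy-6-methyl-2-pyranones into 4-methoxy-2-pyranones rather than the 2-methoxy-4-pyranone isomers.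

Step 4
Reactants: 6 trimethyl orthopropionate (1,1,1-trimethoxypropane)
Product: 7 1,1-dimethoxyprop-1-ene
Conditions: Al(OtBu)3 (0.35 equiv), neat, reflux under a fractionating column, slow distillation; redistilled
Reagents that add atoms: none
Why: Aluminium alkoxide dealcoholation of an orthoester, a formal 1,2-elimination in which the methanol is held on aluminium as methoxide while tert-butanol and the lower-boiling ketene acetal distil, so the elimination cannot reverse.

Step 5
Reactants: 5 methyl 4-methoxy-6-methyl-2-oxo-2H-pyran-5-carboxylate; 7 1,1-dimethoxyprop-1-ene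
Product: 10 methyl 2,4-dimethoxy-5,6-dimethylbenzoate, via bridged lactone 8 (not isolated), via dimethoxycyclohexadiene 9 (not isolated)
Conditions: 7 (4 equiv), mesitylene, base-washed sealed tube, Ar, 160 °C
Reagents that add atoms: none
Why: The electron-rich alkene of 7 adds across C6 and C3 of the electron-poor diene of 5 in an inverse-electron-demand Diels–Alder reaction (asynchronous, the C6–CHCH3 bond leading) to give bridged lactone 8, which at this temperature expels CO2 by retro-[4+2] to diene 9, and 9 aromatizes by 1,2-loss of methanol (H from C5', OCH3 from C4'). The closest known reaction type is the conversion of alkyl 2-pyranone-5-carboxylates (coumalates, 6-substituted ones included) and 2-pyranone-3-carboxylates into alkoxybenzoates with ketene acetals. Ring A is closed by an intermolecular [4+2] cycloaddition that forms C5'–C6' and C3'–C4' together, pyranone C5, C4, C3 and C6 becoming C1', C2', C3' and C6' and the two alkene carbons of 7 becoming C4' and C5'. The stereocentres of 8 and 9 are erased on aromatization, so neither endo/exo nor facial selectivity is needed and 10 is achiral. The one selectivity required is regiochemical and is secured by polarization: C6 is the acceptor terminus (β to the 5-ester, δ to the lactone carbonyl) whereas C3 is enriched by the 4-methoxy group, and the largest HOMO coefficient of 7 lies on its methyl-bearing carbon, so CH3 ends at C5' and oxygen at C4'. Because the 4-methoxy and 6-methyl groups make 5 a poorer acceptor than a coumalate, an excess of 7, a high-boiling inert solvent and an acid-free sealed vessel are used.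

Step 6
Reactants: 10 methyl 2,4-dimethoxy-5,6-dimethylbenzoate
Product: 12 methyl 3-formyl-2,4-dimethoxy-5,6-dimethylbenzoate, via chloro(methoxy)methyl arene 11 (not isolated)
Conditions: Cl2CHOMe, TiCl4, CH2Cl2, −78 to 0 °C; then ice/1 M HCl
Reagents that add atoms: dichloromethyl methyl ether, COC(Cl)Cl; water, O
Why: Rieche formylation at C3, which is the only ring C–H and is activated by both ortho methoxy groups; it gives 11, which hydrolyses to the aldehyde on work-up, and any partial ether cleavage by TiCl4 is harmless because step 7 removes both ethers.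

Step 7
Reactants: 12 methyl 3-formyl-2,4-dimethoxy-5,6-dimethylbenzoate
Product: 14 methyl 3-formyl-2,4-dihydroxy-5,6-dimethylbenzoate, via bis(dichloroboryl) ether 13 (not isolated)
Conditions: BCl3 (4 equiv), CH2Cl2, −78 to 0 °C; then H2O
Reagents that add atoms: none
Why: Chelation-directed BCl3 cleavage of aryl methyl ethers ortho to carbonyl groups, in which each ether has a carbonyl partner of its own (C2–OCH3 the ester, C4–OCH3 the aldehyde), so both should fall to 13 while the ester methyl survives at 0 °C.

Step 8
Reactants: 14 methyl 3-formyl-2,4-dihydroxy-5,6-dimethylbenzoate (one portion)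
Product: 16 methyl 2,4-dihydroxy-3,5,6-trimethylbenzoate, via benzylic alcohol 15 (not isolated)
Conditions: H2 (1 atm), 10% Pd/C, AcOH, cat. HCl, rt
Reagents that add atoms: none
Why: Catalytic hydrogenation of the aldehyde to 15 and acid-assisted hydrogenolysis of its benzylic C–O bond, which the two ortho hydroxy groups activate; this is the usual CHO to CH3 conversion of o-hydroxybenzaldehydes and leaves ester and phenols untouched.

Step 9
Reactants: 14 methyl 3-formyl-2,4-dihydroxy-5,6-dimethylbenzoate (second portion)
Product: 17 3-formyl-2,4-dihydroxy-5,6-dimethylbenzoic acid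
Conditions: conc. H2SO4, 0 °C to rt; then ice
Reagents that add atoms: water, O
Why: Acid hydrolysis by unimolecular acyl–oxygen fission (AAC1, as with mesitoates), the pathway open to a di-ortho-substituted, electron-rich benzoate that resists saponification; the ring has no free position to sulfonate and the formyl group slows protodecarboxylation.

Step 10
Reactants: 17 3-formyl-2,4-dihydroxy-5,6-dimethylbenzoic acid; 16 methyl 2,4-dihydroxy-3,5,6-trimethylbenzoate
Product: 19 pseudocyphellarin A (methyl 4-[(3-formyl-2,4-dihydroxy-5,6-dimethylbenzoyl)oxy]-2-hydroxy-3,5,6-trimethylbenzoate), via O-acylisourea 18 (not isolated)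
Conditions: DCC, toluene, rt
Reagents that add atoms: none
Why: Carbodiimide esterification, the standard way to join unprotected o-hydroxy acids and resorcylate esters to depsides; both hydroxy groups of 17 are tied up in hydrogen bonds to CHO and carboxyl and the C2–OH of 16 in one to its ester, so the C4–OH of 16 is the only free nucleophile for 18.

Compound list
1 | dimethyl 3-oxopentanedioate | COC(=O)CC(=O)CC(=O)OC | starting material
2 | acetyl chloride | CC(Cl)=O | starting material
3 | dimethyl 2-acetyl-3-oxopentanedioate | COC(=O)CC(=O)C(C(C)=O)C(=O)OC | intermediate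
4 | methyl 4-hydroxy-6-methyl-2-oxo-2H-pyran-5-carboxylate | COC(=O)C1=C(C)OC(=O)C=C1O | intermediate
5 | methyl 4-methoxy-6-methyl-2-oxo-2H-pyran-5-carboxylate | COC(=O)C1=C(C)OC(=O)C=C1OC | intermediate
6 | trimethyl orthopropionate | CCC(OC)(OC)OC | starting material
7 | 1,1-dimethoxyprop-1-ene | CC=C(OC)OC | intermediate
8 | methyl 5,8,8-trimethoxy-1,7-dimethyl-3-oxo-2-oxabicyclo[2.2.2]oct-5-ene-6-carboxylate (racemic, endo/exo mixture, not isolated) | COC(=O)C1=C(OC)C2C(=O)OC1(C)C(C)C2(OC)OC | intermediate
9 | methyl 4,4,6-trimethoxy-2,3-dimethylcyclohexa-1,5-diene-1-carboxylate (racemic, not isolated) | COC(=O)C1=C(C)C(C)C(OC)(OC)C=C1OC | intermediate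
10 | methyl 2,4-dimethoxy-5,6-dimethylbenzoate | COC(=O)c1c(C)c(C)c(OC)cc1OC | intermediate
11 | methyl 3-[chloro(methoxy)methyl]-2,4-dimethoxy-5,6-dimethylbenzoate (racemic, not isolated) | COC(=O)c1c(C)c(C)c(OC)c(C(Cl)OC)c1OC | intermediate
12 | methyl 3-formyl-2,4-dimethoxy-5,6-dimethylbenzoate | COC(=O)c1c(C)c(C)c(OC)c(C=O)c1OC | intermediate
13 | methyl 2,4-bis[(dichloroboranyl)oxy]-3-formyl-5,6-dimethylbenzoate (not isolated) | COC(=O)c1c(C)c(C)c(OB(Cl)Cl)c(C=O)c1OB(Cl)Cl | intermediate
14 | methyl 3-formyl-2,4-dihydroxy-5,6-dimethylbenzoate | COC(=O)c1c(C)c(C)c(O)c(C=O)c1O | intermediate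
15 | methyl 2,4-dihydroxy-3-(hydroxymethyl)-5,6-dimethylbenzoate (not isolated) | COC(=O)c1c(C)c(C)c(O)c(CO)c1O | intermediate
16 | methyl 2,4-dihydroxy-3,5,6-trimethylbenzoate | COC(=O)c1c(C)c(C)c(O)c(C)c1O | intermediate
17 | 3-formyl-2,4-dihydroxy-5,6-dimethylbenzoic acid | OC(=O)c1c(C)c(C)c(O)c(C=O)c1O | intermediate
18 | O-(3-formyl-2,4-dihydroxy-5,6-dimethylbenzoyl)-N,N'-dicyclohexylisourea (not isolated) | O=Cc1c(O)c(C)c(C)c(C(=O)OC(=NC2CCCCC2)NC2CCCCC2)c1O | intermediate
19 | pseudocyphellarin A | COC(=O)c1c(C)c(C)c(OC(=O)c2c(C)c(C)c(O)c(C=O)c2O)c(C)c1O | target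
20 | dimethyl malonate (fallback to step 5 only) | COC(=O)CC(=O)OC | starting material
21 | (E)-3-methylpent-3-en-2-one (fallback to step 5 only) | C/C=C(\C)C(C)=O | starting material

Total step count: 10.
Longest linear sequence: 8 steps (1, 2, 3, 5, 6, 7, 9, 10; the branch through step 8 is equally long).

Steps most likely to fail

Step 5. The cycloaddition may stall because the 4-methoxy and 6-methyl groups raise the LUMO of the diene and crowd C6. At the temperature needed, the ketene acetal may also be consumed by oligomerization or by addition–elimination at C4. The fallback gives up the pyranone line and builds the same ring by anionic annulation and dehydrogenation. It sets out from dimethyl malonate 20 and (E)-3-methylpent-3-en-2-one 21 and comes back to the route at 14. NaOMe in refluxing MeOH should bring about Michael addition of 20 to C4 of 21, followed by Claisen closure of the ketone methyl group onto one ester, to give methyl 5,6-dimethyl-2,4-dioxocyclohexane-1-carboxylate F1. Br2 in DMF (0 °C, then 80 °C) should brominate and dehydrobrominate this dione to methyl 2,4-dihydroxy-5,6-dimethylbenzoate F2. Rieche formylation (Cl2CHOMe, TiCl4, CH2Cl2) at C3, the only free ring position, then gives 14, so steps 6 and 7 are no longer needed.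

Step 10. The activated acid may rearrange to the N-acylurea, or acylate a hydroxy group of a second acid molecule, before it meets the C4 hydroxy group of 16, which lies between two methyl groups. The fallback masks the ring A phenols during the coupling and moves the ether cleavage to the end. It sets out from 12 and 16 and comes back to the route at 19. Conc. H2SO4 (as in step 9) should convert 12 into 3-formyl-2,4-dimethoxy-5,6-dimethylbenzoic acid F3. Trifluoroacetic anhydride in toluene at rt turns this into 3-formyl-2,4-dimethoxy-5,6-dimethylbenzoic trifluoroacetic anhydride F4, which reacts by the dissociative pathway open to hindered electron-rich aroyl derivatives. It should acylate the C4–OH of 16 to give methyl 4-[(3-formyl-2,4-dimethoxy-5,6-dimethylbenzoyl)oxy]-2-hydroxy-3,5,6-trimethylbenzoate F5. BCl3 in CH2Cl2 (−78 to 0 °C) then removes both methyl ethers, each next to a carbonyl group, and gives 19.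

Step 9. In conc. H2SO4, ester cleavage may be slower than protodecarboxylation of the acid formed or loss of the formyl group by ipso protonation. The fallback exchanges the ester, before the aldehyde is present, for one that leaves by alkyl–oxygen cleavage. It sets out from 10 and comes back to the route at 17. KOH in DMSO–H2O at 100 °C should saponify 10 to 2,4-dimethoxy-5,6-dimethylbenzoic acid F6. BnBr and K2CO3 in DMF give benzyl 2,4-dimethoxy-5,6-dimethylbenzoate F7. Rieche formylation as in step 6 gives benzyl 3-formyl-2,4-dimethoxy-5,6-dimethylbenzoate F8. Excess BCl3 in CH2Cl2 should then cleave the two ethers and the benzyl ester in one operation to give 17. Compound 14 for ring B is still taken from step 7.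

Further compounds
F1 | step 5 | methyl 5,6-dimethyl-2,4-dioxocyclohexane-1-carboxylate (racemic diastereomer mixture) | COC(=O)C1C(C)C(C)C(=O)CC1=O
F2 | step 5 | methyl 2,4-dihydroxy-5,6-dimethylbenzoate | COC(=O)c1c(C)c(C)c(O)cc1O
F3 | step 10 | 3-formyl-2,4-dimethoxy-5,6-dimethylbenzoic acid | OC(=O)c1c(C)c(C)c(OC)c(C=O)c1OC
F4 | step 10 | 3-formyl-2,4-dimethoxy-5,6-dimethylbenzoic trifluoroacetic anhydride | O=Cc1c(OC)c(C)c(C)c(C(=O)OC(=O)C(F)(F)F)c1OC
F5 | step 10 | methyl 4-[(3-formyl-2,4-dimethoxy-5,6-dimethylbenzoyl)oxy]-2-hydroxy-3,5,6-trimethylbenzoate | COC(=O)c1c(C)c(C)c(OC(=O)c2c(C)c(C)c(OC)c(C=O)c2OC)c(C)c1O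
F6 | step 9 | 2,4-dimethoxy-5,6-dimethylbenzoic acid | OC(=O)c1c(C)c(C)c(OC)cc1OC
F7 | step 9 | benzyl 2,4-dimethoxy-5,6-dimethylbenzoate | COc1cc(OC)c(C(=O)OCc2ccccc2)c(C)c1C
F8 | step 9 | benzyl 3-formyl-2,4-dimethoxy-5,6-dimethylbenzoate | COc1c(C=O)c(OC)c(C(=O)OCc2ccccc2)c(C)c1C
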